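The numbers in the tables are simulated from invented constants, and the scatter is random.

The eta run holds 2.24 times the free catalyst of the epsilon run, yet its target at 5.00 min stands at 40.5 % against 17.6 %.

the same everywhere: substrate 20 mM
- epsilon: reagent 1.2 equiv; free catalyst 0.067 mol%; run made earlier
- eta: reagent 1.2 equiv; free catalyst 0.15 mol%; run made earlier
- flask: reagent 1.20 equiv; free catalyst 0.1 mol%

- epsilon (time / min: target / %): 0.417: 0.9; 0.667: 1.9; 0.833: 2.6; 1.33: 3.4; 2.00: 7.7; 3.00: 7.9; 5.00: 17.6
- eta (time / min: target / %): 0.417: 3.0; 0.667: 3.3; 0.833: 6.8; 1.33: 11.1; 2.00: 19.1; 3.00: 26.8; 5.00: 40.5

(standard deviation of a reading: 1 percentage point)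

* apparent order in free catalyst when 10 % of the substrate are converted (percent change of the rate of making target for one percent more free catalyst charged)
* apparent order in reagent when 10 % of the substrate are converted (percent change of the rate of making target for one percent more reagent charged)

- what has left substrate counts as converted, also if it is not yet product
- no earlier run changes the charge of reagent; that part of a forecast is a guess

Take the first-order law in closed form, so that a target fraction y at time t gives the constant k = −ln(1 − y)/t. The last readings give 0.0387 min⁻¹ for the epsilon run and 0.104 min⁻¹ for the eta run. Their ratio of 2.69 is larger than the loading ratio. The eta constant returns 26.8 % at 3.00 min, where the reading is 26.8 %, but 6.70 % at 0.667 min, where the reading is 3.3 %, so on that run the closed form describes the later readings and stands above the early ones.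

The logarithm of the constants' ratio over that of the loadings gives a catalyst exponent of 1.22. It rests on two readings with a scatter of 1 percentage point, and it is my order in free catalyst. It gives 0.0632 min⁻¹ as the flask's target constant, the eta constant scaled by the loading ratio raised to that exponent.

The weak link is reading target as conversion: on that footing the flask reaches 10 % conversion at 1.67 min. No run varies the reagent, so my order in reagent is a guess of 0.5.

The forecast gives 1.3 for free catalyst, above my 1.22, and 0.5 for reagent, saying “The reagent order is therefore a guess”.

The flask gives 1.3 in free catalyst and 0.47 in reagent.

    substrate + free catalyst → free catalyst + open intermediate (k = 145 M⁻¹ s⁻¹)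
    free catalyst + open intermediate ⇌ catalyst intermediate (K = 150 M⁻¹, k = 7920 M⁻¹ s⁻¹)
    reagent + catalyst intermediate → free catalyst + target (k = 256 M⁻¹ s⁻¹)
    substrate + reagent → uncatalysed product (k = 0.100 M⁻¹ s⁻¹)

The flask reaches 10 % conversion at 0.347 min, much earlier than my 1.67 min, so that link breaks: substrate leaves well ahead of target. As a constant for target, though, 0.0632 min⁻¹ gives 31.6 % at 6.00 min, and the flask holds 31.9 %. Scaled to the epsilon loading, it gives 7.45 % at 2.00 min, where that run read 7.7 %.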